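## The problem

Target 7, (1R,2R)-1-(3,4-dimethoxyphenyl)-2-methyl-3-oxobutyl 3,4-dimethoxybenzoate, is an open chain C1–C4. C1 is benzylic and carries the aroyloxy group, C2 carries a methyl group, and C3 is a methyl ketone; no ring has to be closed. The stereocentres C1 and C2 are adjacent and both R, which places the C1–O and C2–CH3 bonds syn in the zigzag drawing and the hydrogens on C1 and C2 on one side. They sit in a labile setting: C2–H is α to the ketone and epimerises through the enol, and C1 bears a carboxylate leaving group β to the ketone on an electron-rich benzylic carbon. Base therefore causes E1cB loss of the acid to a conjugated enone, and acid ionises C1. The usual last step, acylation of a β-hydroxy ketone, is thus the operation the product tolerates worst, and C2 is the internal α-carbon of a butanone unit, not the one that enolises kinetically. The feature used here is that the ester carbonyl carbon and the ketone carbon C3 are 1,4-related through O–C1–C2. Joined by a bond they close the five-membered ring O–C1–C2–C3–C(ester), a furan skeleton with aryl groups on both α-carbons and methyl groups on both β-carbons. Because both aryl groups are the same 3,4-dimethoxyphenyl ring, that furan (4) is C2v-symmetric: cleaving either C=C gives the same enol ester 6, with ester and ketone formed together. 6 lacks only the two syn hydrogens, so one suprafacial addition of H2 to its Z double bond sets both stereocentres at once under neutral conditions.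

## Retrosynthesis

**7 to 6.** The C1–H and C2–H bonds are cut. The neighbouring cuts, C1–C2 (aldol) and acyl C–O (esterification), both end in a β-hydroxy ketone that must be acylated next to its own acidic C2–H. Removing the two hydrogens instead leaves (Z)-enol ester 6, which is achiral, has both carbonyl groups and all 22 carbons in place, and has no hydrogen on C2 and so no E1cB path. The forward reaction must add H2 to one face of a tetrasubstituted C=C. Syn addition to the Z isomer (acyloxy cis to acetyl, aryl cis to methyl) can only give the (1R,2R)/(1S,2S) pair, so relative configuration follows from geometry and only the face has to be chosen by a chiral catalyst. The ester carbonyl offers a chelating handle for that.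

**6 to 4.** In the retrosynthetic sense the ester carbonyl carbon and C3 are joined as a C=C bond, which turns 6 into furan 4. Forward, one furan C=C is cleaved by ozone through methoxy hydroperoxide 5. The other conceivable way to an enol ester, O-acylation of a 1,3-dicarbonyl enolate, would have to choose between two oxygens. It is expected to acylate the wrong one, because the acetyl oxygen is the more nucleophilic and the aroyl-conjugated isomer the more stable. The ring cleavage has no such choice: the two C=C bonds of 4 are related by symmetry, and the ring delivers the Z geometry that step 4 needs. 4 has no stereocentre and no carbonyl group. The forward step asks ozone to react as a 1,3-dipole across one C=C only and to stop after one equivalent.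

**4 to 3.** Both ring C–O bonds are cut (Paal–Knorr retron), giving 1,4-diketone 3. Its two stereocentres are irrelevant, since both diastereomers dehydrate to the same furan. The forward step asks only for acid and removal of water.

**3 to 1.** The central C2–C3 bond of 3 is cut into two identical halves, each the enolate 2 of commercial ketone 1. Forward, this is an oxidative enolate homocoupling. All 22 carbon atoms of 7 come from two molecules of one C11 ketone, and no cross-coupling selectivity is needed.

## Roads not taken

Alternative 1: the obvious route cuts the acyl C–O bond and then the C1–C2 bond. Forward, an asymmetric syn-aldol reaction (for instance an Evans aldol of a propionyl oxazolidinone with the aryl aldehyde, then conversion of the imide into the methyl ketone) gives hydroxy ketone A1, which is acylated with the aroyl chloride. The chosen plan is better for two reasons. A1 cannot be reached directly, because the C4 ketone enolises at the wrong α-carbon, so an auxiliary and two or three functional-group steps are needed. And the last step acylates a β-hydroxy ketone under amine base, where the product is set up for E1cB elimination, retro-aldol cleavage and epimerisation at C2. In the chosen route no intermediate that has both the C2–H and the C1 leaving group meets a base, and the ester is never made by acylation.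

Alternative 2: cut the same C1–C2 bond at the alkene oxidation level, with the ketone masked. Forward, (Z)-crotylboration of the aryl aldehyde with a diisopinocampheylborane reagent gives syn homoallylic alcohol A2, esterification gives A3, and Tsuji–Wacker oxidation of the vinyl group gives the methyl ketone. This is the strongest competitor: three steps with close precedent, and the ester is installed before the ketone exists. It was not chosen because it needs a stoichiometric chiral reagent and three different building blocks where the chosen route needs one ketone and a catalyst. It also forms the sensitive β-acyloxy ketone under acidic palladium/copper chloride conditions, where alkene migration through a palladium hydride and enolisation both touch C2. It makes no use of the symmetry of the target.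

Alternative 3: cut only the C1–H bond, by dynamic kinetic resolution. Forward, ruthenium–TsDPEN transfer hydrogenation of racemic 2-methyl-1,3-diketone A4, whose C2 centre racemises through the enol, gives A1, which is acylated as in Alternative 1. The structure works against this stereoconvergent idea. A4 has two ketones, and the one that must be reduced is the 3,4-dimethoxybenzoyl carbonyl, a vinylogous ester less electrophilic than the acetyl group, so reduction is expected at the wrong carbonyl. Even if it succeeds, the route ends in the same hazardous acylation of A1.

Key step: step 4

Assumption: ketone 1, LiN(iPr)2 solution and both antipodes of the rhodium–Me-BPE precatalyst are taken as commercially available.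

## Steps

Step 1
Reactants: 1 1-(3,4-dimethoxyphenyl)propan-1-one (two molecules)
Product: 3 1,4-bis(3,4-dimethoxyphenyl)-2,3-dimethylbutane-1,4-dione, via lithium enolate 2 (not isolated)
Conditions: LiN(iPr)2 (1.05 equiv), THF, −78 °C; then CuCl2 (1.1 equiv), DMF, −78 °C to rt
Reagents that add atoms: none
Why: Oxidative homocoupling of a lithium enolate: one-electron oxidation by divalent copper joins two α-carbons, a reaction type well established for aryl ethyl ketones. The two new stereocentres need no control because the meso and racemic forms of 3 converge on 4 in step 2.

Step 2
Reactants: 3 1,4-bis(3,4-dimethoxyphenyl)-2,3-dimethylbutane-1,4-dione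
Product: 4 2,5-bis(3,4-dimethoxyphenyl)-3,4-dimethylfuran
Conditions: TsOH·H2O (10 mol %), toluene, reflux, Dean–Stark trap
Reagents that add atoms: none
Why: Paal–Knorr furan synthesis: acid-catalysed attack of one enol oxygen on the other carbonyl and loss of water, driven by aromatisation. Both stereocentres of 3 become sp2, so the diastereomer mixture funnels into one achiral, C2v-symmetric furan.

Step 3
Reactants: 4 2,5-bis(3,4-dimethoxyphenyl)-3,4-dimethylfuran
Product: 6 (Z)-1-(3,4-dimethoxyphenyl)-2-methyl-3-oxobut-1-en-1-yl 3,4-dimethoxybenzoate, via methoxy hydroperoxide 5 (not isolated)
Conditions: O3 (1.0 equiv, titrated solution in CH2Cl2), CH2Cl2–MeOH 4:1, −78 °C; then Me2S (3 equiv), −78 °C to rt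
Reagents that add atoms: ozone, [O-][O+]=O
Why: Ozonolysis of one furan C=C (1,3-dipolar cycloaddition, then cycloreversion by the Criegee mechanism): the oxygen-bearing carbon becomes the ester carbonyl directly and the methyl-bearing carbon a carbonyl oxide that methanol traps as 5, which Me2S reduces to the ketone with release of the methanol. The two C=C bonds of 4 are equivalent by symmetry, so only one constitution can result, and the former ring holds the acyloxy and acetyl groups cis (Z). The remaining C=C of 6 is an electron-poor β-acyloxy enone that one equivalent of ozone at −78 °C should leave alone.

Step 4
Reactants: 6 (Z)-1-(3,4-dimethoxyphenyl)-2-methyl-3-oxobut-1-en-1-yl 3,4-dimethoxybenzoate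
Product: 7 (1R,2R)-1-(3,4-dimethoxyphenyl)-2-methyl-3-oxobutyl 3,4-dimethoxybenzoate
Conditions: H2 (30 bar), [Rh(cod)(Me-BPE)]OTf (5 mol %, the enantiomer that gives 7 in a two-run screen), CH2Cl2, 25 °C
Reagents that add atoms: none
Why: Proposed new method: the closest known reaction type is the rhodium–bis(phospholane)-catalysed asymmetric hydrogenation of enol esters and of tetrasubstituted β,β-disubstituted enamides, which has not been shown on an acyclic tetrasubstituted β-acyloxy enone. The cationic monovalent rhodium centre is expected to bind 6 through the C1=C2 bond and the carbonyl oxygen of the aroyloxy group; after oxidative addition of H2, hydride migrates to C2, rhodium is left on C1 as an α-acyloxy benzylic alkyl held in a five-membered chelate, and C–H reductive elimination with retention puts the second hydrogen on the same face. No ring is closed. Because the addition is suprafacial and the ring origin of 6 fixes the Z geometry, the relative configuration at C1 and C2 can only be syn, so the catalyst has to choose only the face. Both stereocentres are set together by the face the C2-symmetric ligand exposes; (1R,2R) requires hydrogen on the face that is Re at C1 and Si at C2 of 6. The enantiomer of the ligand is chosen so that this face reacts, and the sense has to be confirmed on 7. The step needs chemoselectivity for C=C over the ketone and the benzylic C–O bond, which cationic rhodium–bisphosphine catalysts normally give, and it needs the acetyl group not to divert the cycle through an oxygen-bound rhodium enolate that could scramble C2; the non-coordinating solvent and the five-membered ester chelate are relied on for this. The push–pull polarisation of the C=C (acyloxy donor, acetyl acceptor) should help hydride insertion into an otherwise hindered alkene.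

## Compound list

1 | 1-(3,4-dimethoxyphenyl)propan-1-one | CCC(=O)c1ccc(OC)c(OC)c1 | starting material
2 | lithium (Z)-1-(3,4-dimethoxyphenyl)prop-1-en-1-olate | C/C=C(\[O-])c1ccc(OC)c(OC)c1.[Li+] | intermediate
3 | 1,4-bis(3,4-dimethoxyphenyl)-2,3-dimethylbutane-1,4-dione (mixture of meso and racemic diastereomers) | COc1ccc(C(=O)C(C)C(C)C(=O)c2ccc(OC)c(OC)c2)cc1OC | intermediate
4 | 2,5-bis(3,4-dimethoxyphenyl)-3,4-dimethylfuran | COc1ccc(-c2oc(-c3ccc(OC)c(OC)c3)c(C)c2C)cc1OC | intermediate
5 | (Z)-3-hydroperoxy-3-methoxy-1-(3,4-dimethoxyphenyl)-2-methylbut-1-en-1-yl 3,4-dimethoxybenzoate (racemic at C3) | COc1ccc(C(=O)O/C(c2ccc(OC)c(OC)c2)=C(/C)C(C)(OC)OO)cc1OC | intermediate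
6 | (Z)-1-(3,4-dimethoxyphenyl)-2-methyl-3-oxobut-1-en-1-yl 3,4-dimethoxybenzoate | COc1ccc(C(=O)O/C(c2ccc(OC)c(OC)c2)=C(/C)C(C)=O)cc1OC | intermediate
7 | (1R,2R)-1-(3,4-dimethoxyphenyl)-2-methyl-3-oxobutyl 3,4-dimethoxybenzoate | COc1ccc(C(=O)O[C@@H](c2ccc(OC)c(OC)c2)[C@@H](C)C(C)=O)cc1OC | target

## Step count and risks

Total step count: 4. Longest linear sequence: 4 steps (1 to 7).

**Step 4 (key step; bears the label "Proposed new method:").** The most likely failures are:
- slow or no turnover, because a tetrasubstituted enol ester with a twisted aryl group binds cationic rhodium weakly;
- poor facial selectivity;
- erosion of the syn relationship, if the cycle runs through ketone coordination and an oxygen-bound rhodium enolate, or if the double bond isomerises from Z to E before reduction;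
- 1,5-acyl transfer from the enol oxygen to the ketone oxygen before reduction.

Fallback (known chemistry): from 6, hydrogenation with the achiral complex [Ir(cod)(PCy3)(py)]PF6 in CH2Cl2, a catalyst type established for carbonyl-directed hydrogenation of tetrasubstituted alkenes, adds H2 suprafacially to the Z alkene. It gives the syn ester as the racemate, that is 7 together with its mirror image (1S,2S)-1-(3,4-dimethoxyphenyl)-2-methyl-3-oxobutyl 3,4-dimethoxybenzoate F1. 7 and F1 are separated by preparative chromatography on a polysaccharide-carbamate chiral stationary phase, and the route is rejoined at 7. This replaces asymmetric catalysis by a geometry-controlled racemic reduction and a resolution.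

**Step 3.** Ozone may fail to react as a 1,3-dipole across one C=C and instead attack an α-carbon, lose O2 and open the ring (formal 1,4-oxygenation), a known side path of aryl-substituted furans. Further risks are over-oxidation of the remaining C=C or of the dimethoxyphenyl rings if more than one equivalent is delivered, and methanolysis of the acyl group of the vinylogous anhydride during work-up.

**Step 1.** The oxidative coupling may be accompanied by α-chlorination of the enolate by CuCl2 and by incomplete conversion.

Fallback: from 1, bromination with CuBr2 (EtOAc–CHCl3, reflux) gives 2-bromo-1-(3,4-dimethoxyphenyl)propan-1-one F2. F2 alkylates enolate 2 (made from a second portion of 1 with LiN(iPr)2) in an SN2 reaction and rejoins the route at 3. A two-electron alkylation replaces the one-electron coupling.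

## Further compounds

F1 | step 4 | (1S,2S)-1-(3,4-dimethoxyphenyl)-2-methyl-3-oxobutyl 3,4-dimethoxybenzoate (enantiomer of 7) | COc1ccc(C(=O)O[C@H](c2ccc(OC)c(OC)c2)[C@H](C)C(C)=O)cc1OC
F2 | step 1 | 2-bromo-1-(3,4-dimethoxyphenyl)propan-1-one (racemic) | CC(Br)C(=O)c1ccc(OC)c(OC)c1
A1 | alternative 1 | (3R,4R)-4-(3,4-dimethoxyphenyl)-4-hydroxy-3-methylbutan-2-one | O[C@@H](c1ccc(OC)c(OC)c1)[C@@H](C)C(C)=O
A2 | alternative 2 | (1R,2S)-1-(3,4-dimethoxyphenyl)-2-methylbut-3-en-1-ol | O[C@@H](c1ccc(OC)c(OC)c1)[C@@H](C)C=C
A3 | alternative 2 | (1R,2S)-1-(3,4-dimethoxyphenyl)-2-methylbut-3-en-1-yl 3,4-dimethoxybenzoate | COc1ccc(C(=O)O[C@@H](c2ccc(OC)c(OC)c2)[C@@H](C)C=C)cc1OC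
A4 | alternative 3 | 1-(3,4-dimethoxyphenyl)-2-methylbutane-1,3-dione (racemic) | CC(=O)C(C)C(=O)c1ccc(OC)c(OC)c1
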